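**Remark on the chemistry:** the target has no stereocentre and is achiral, so no enantiocontrol is needed; the route only has to deliver the constitution.

## Retrosynthetic overview

1. Target 16 ⇐ threefold bromination of ring A (C4, C5, C6) of phenol 15 ⇐ MOM ether 14.
2. 14 ⇐ ring B opened at C1'–C2' and C5'–C6': aryl ethynyl ether 10 (ether O, C1', C6') plus 3,5-dibromo-2-pyrone 12 (C2'–C5'), with loss of CO2.
3. 10 ⇐ dichlorovinyl ether 7 ⇐ phenol 4 + trichloroethylene 5; 4 ⇐ o-vanillin 1; 12 ⇐ coumalic acid 11.
4. Feature used: ring B is a benzene with the ether oxygen on C1', bromine on C2' and C4', and hydrogen on C3', C5', C6'. This is the 3,5-dibromo pattern of the pyrone (C3→C2', C5→C4') placed next to an oxygen-bearing alkyne carbon.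
5. Ring order: ring A is bought (o-vanillin); ring B is built de novo in step 6.

Key step: step 6

## Route

**Step 1**
Reactants: 1 o-vanillin (2-hydroxy-3-methoxybenzaldehyde)
Product: 2 3-methoxy-2-(methoxymethoxy)benzaldehyde
Conditions: MOMCl, i-Pr2NEt, CH2Cl2, 0 °C → rt
Reagents that add atoms: chloromethyl methyl ether, COCCl
Why: O-alkylation of the phenol (MOM protection) masks the oxygen that becomes the free OH of the target and withstands the later base, peracid and butyllithium steps.

**Step 2**
Reactants: 2 3-methoxy-2-(methoxymethoxy)benzaldehyde
Product: 4 3-methoxy-2-(methoxymethoxy)phenol, via aryl formate 3 (not isolated)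
Conditions: mCPBA, CH2Cl2, 0 °C → rt; then K2CO3 (cat.), MeOH, rt
Reagents that add atoms: mCPBA, OOC(=O)c1cccc(Cl)c1
Why: Baeyer–Villiger (Dakin-type) oxidation; the electron-rich ortho-alkoxy aryl group should migrate in preference to hydride, and the formate is then cleaved by methanolysis.

**Step 3**
Reactants: 4 3-methoxy-2-(methoxymethoxy)phenol; 5 trichloroethylene
Product: 7 1-{[(E)-1,2-dichloroethenyl]oxy}-3-methoxy-2-(methoxymethoxy)benzene, via dichloroacetylene 6 (not isolated)
Conditions: K2CO3, DMF, 70 °C
Reagents that add atoms: none
Why: Base-mediated vinylation of a phenol with trichloroethylene; dehydrochlorination gives dichloroacetylene in the flask, and anti addition of the phenoxide O–H across it should give the (E)-1,2-dichlorovinyl ether.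

**Step 4**
Reactants: 7 1-{[(E)-1,2-dichloroethenyl]oxy}-3-methoxy-2-(methoxymethoxy)benzene
Product: 10 1-(ethynyloxy)-3-methoxy-2-(methoxymethoxy)benzene, via chloroethynyl ether 8 (not isolated), via lithium aryloxyacetylide 9 (not isolated)
Conditions: n-BuLi (2.2 equiv), THF, −78 → −40 °C; H2O, −78 °C; cold extraction, kept as a dry PhMe solution
Reagents that add atoms: none
Why: Dichlorovinyl ether to ynol ether conversion: deprotonation and loss of LiCl give the chloroalkyne, chlorine–lithium exchange gives the acetylide, and protonation gives the terminal ynol ether; at −78 °C this should outrun ortho-lithiation next to the MOM group.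

**Step 5**
Reactants: 11 coumalic acid
Product: 12 3,5-dibromo-2H-pyran-2-one
Conditions: NBS (2.5 equiv), LiOAc, MeCN–H2O, rt
Reagents that add atoms: N-bromosuccinimide, O=C1CCC(=O)N1Br
Why: Bromodecarboxylation of the pyrone carboxylate (ipso substitution of CO2H at C5) combined with electrophilic bromination at C3 is the established access to this dibromopyrone.

**Step 6**
Reactants: 10 1-(ethynyloxy)-3-methoxy-2-(methoxymethoxy)benzene; 12 3,5-dibromo-2H-pyran-2-one
Product: 14 1-(2,4-dibromophenoxy)-3-methoxy-2-(methoxymethoxy)benzene, via bridged bicyclic lactone 13 (not isolated)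
Conditions: 10 (1.5 equiv), BHT (cat.), dry PhMe, sealed tube, 80 → 110 °C
Reagents that add atoms: none
Why: The electron-poor diene of 12 (C3=C4–C5=C6) and the electron-rich alkyne of 10 should combine in a concerted, asynchronous inverse-electron-demand [4+2] cycloaddition, in which the nucleophilic terminal alkyne carbon bonds ahead to the electrophilic C6 of the pyrone while the oxygen-bearing carbon closes onto C3, and the bicyclic lactone 13 then expels CO2 by retro-[4+2] to give the arene. The closest known reaction type is the 2-pyrone–alkyne Diels–Alder/decarboxylation benzannulation, together with the cycloadditions of 3,5-dibromo-2-pyrone with enol ethers, which place the alkoxy carbon next to the brominated bridgehead. Ring B is closed as a six-membered carbocycle in intermolecular [4+2] mode through the C1'–C2' and C5'–C6' bonds and is aromatised by the cycloreversion. No stereocentre persists, because the two bridgehead centres of 13 are destroyed when CO2 leaves. The step needs regioselectivity (oxygen-bearing carbon to C3; the reverse orientation would give the 3,5-dibromophenyl ether), which the matched polarisation of the ynol ether (β-carbon nucleophilic) and of the pyrone (C6 as the δ-acceptor position of the dienoate) should secure, and it needs the alkyne to survive heating, which is helped by the aryl group on oxygen having no β-hydrogen for a retro-ene path to a ketene.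

**Step 7**
Reactants: 14 1-(2,4-dibromophenoxy)-3-methoxy-2-(methoxymethoxy)benzene
Product: 15 2-(2,4-dibromophenoxy)-6-methoxyphenol
Conditions: HCl (conc., cat.), MeOH, 50 °C
Reagents that add atoms: none
Why: Acid-catalysed acetal exchange removes the MOM group; the methyl ether, the diaryl ether and the aryl bromides are inert to these conditions.

**Step 8**
Reactants: 15 2-(2,4-dibromophenoxy)-6-methoxyphenol
Product: 16 3,4,5-tribromo-2-(2,4-dibromophenoxy)-6-methoxyphenol (target)
Conditions: Br2 (3.05 equiv), AcOH, 0 °C → rt
Reagents that add atoms: bromine, BrBr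
Why: Electrophilic aromatic bromination; on ring A, C4 and C6 are each ortho to one ether oxygen and para to the other (OMe and OAr are 1,3-related) and C5 is para to the free OH, whereas ring B carries two bromines and one shared oxygen, so three equivalents should fill ring A only.

## Compound list

1 | o-vanillin (2-hydroxy-3-methoxybenzaldehyde) | COc1cccc(C=O)c1O | starting material
2 | 3-methoxy-2-(methoxymethoxy)benzaldehyde | COCOc1c(OC)cccc1C=O | intermediate
3 | 3-methoxy-2-(methoxymethoxy)phenyl formate | COCOc1c(OC)cccc1OC=O | intermediate (not isolated)
4 | 3-methoxy-2-(methoxymethoxy)phenol | COCOc1c(OC)cccc1O | intermediate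
5 | trichloroethylene | ClC=C(Cl)Cl | starting material
6 | dichloroacetylene | ClC#CCl | intermediate (not isolated)
7 | 1-{[(E)-1,2-dichloroethenyl]oxy}-3-methoxy-2-(methoxymethoxy)benzene | COCOc1c(OC)cccc1O/C(Cl)=C\Cl | intermediate
8 | 1-[(chloroethynyl)oxy]-3-methoxy-2-(methoxymethoxy)benzene | COCOc1c(OC)cccc1OC#CCl | intermediate (not isolated)
9 | lithium [3-methoxy-2-(methoxymethoxy)phenoxy]acetylide | COCOc1c(OC)cccc1OC#C[Li] | intermediate (not isolated)
10 | 1-(ethynyloxy)-3-methoxy-2-(methoxymethoxy)benzene | COCOc1c(OC)cccc1OC#C | intermediate
11 | coumalic acid (2-oxo-2H-pyran-5-carboxylic acid) | O=C(O)c1ccc(=O)oc1 | starting material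
12 | 3,5-dibromo-2H-pyran-2-one | O=c1occ(Br)cc1Br | intermediate
13 | 4,7-dibromo-5-[3-methoxy-2-(methoxymethoxy)phenoxy]-2-oxabicyclo[2.2.2]octa-5,7-dien-3-one (racemic) | O=C1OC2C=C(Oc3cccc(OC)c3OCOC)C1(Br)C=C2Br | intermediate (not isolated)
14 | 1-(2,4-dibromophenoxy)-3-methoxy-2-(methoxymethoxy)benzene | COCOc1c(OC)cccc1Oc1ccc(Br)cc1Br | intermediate
15 | 2-(2,4-dibromophenoxy)-6-methoxyphenol | COc1cccc(Oc2ccc(Br)cc2Br)c1O | intermediate
16 | 3,4,5-tribromo-2-(2,4-dibromophenoxy)-6-methoxyphenol | COc1c(O)c(Oc2ccc(Br)cc2Br)c(Br)c(Br)c1Br | target

## Step count and risks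

Total step count: 8. Longest linear sequence: 7 (steps 1, 2, 3, 4, 6, 7, 8); step 5 is the one-step side branch.

**Step 6 (most likely to fail).** The cycloaddition may be slower than thermal oligomerisation or adventitious hydration of the terminal ynol ether, or the addends may combine partly in the reverse orientation. The fallback builds the diaryl ether by metal-free O-arylation and sets out from phenol 4. The reagent bis(2,4-dibromophenyl)iodonium chloride F1 would be made from 1,3-dibromobenzene with iodyl sulfate in sulfuric acid, followed by chloride exchange. Phenol 4 and F1 with K2CO3 in MeCN at 60 °C should transfer one 2,4-dibromophenyl group to oxygen by ligand coupling at iodine(III). The route is rejoined at 14.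

**Step 4.** The terminal ynol ether may polymerise or hydrate to the aryl acetate during aqueous work-up and concentration. The fallback sets out from 7 and masks the alkyne terminus. The lithium acetylide generated as before is trapped with Me3SiCl at −78 °C to give trimethyl{[3-methoxy-2-(methoxymethoxy)phenoxy]ethynyl}silane F2, which can be purified and stored. F2 is desilylated with K2CO3 (cat.) in MeOH at 0 °C immediately before the cycloaddition and extracted into toluene, so that free 10 is never concentrated. The route is rejoined at 10.

**Step 8.** Stoichiometric control may be lost in the one-pot tribromination: the last substitution on ring A may slow to the rate of attack at C6' of ring B, or the free electron-rich phenol may be oxidised. The fallback stages the bromination behind the protecting group and sets out from 14. NBS (2.0 equiv) in MeCN, with the phenol still masked, should brominate the two positions activated by both ether oxygens and give 1,5-dibromo-2-(2,4-dibromophenoxy)-4-methoxy-3-(methoxymethoxy)benzene F3. HCl in MeOH then gives 3,5-dibromo-2-(2,4-dibromophenoxy)-6-methoxyphenol F4. One equivalent of Br2 in AcOH at 0 °C should fill the remaining position para to the hydroxyl. The route is rejoined at 16.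

## Further compounds

F1 | step 6 | bis(2,4-dibromophenyl)iodonium chloride | Brc1ccc([I+]c2ccc(Br)cc2Br)c(Br)c1.[Cl-]
F2 | step 4 | trimethyl{[3-methoxy-2-(methoxymethoxy)phenoxy]ethynyl}silane | COCOc1c(OC)cccc1OC#C[Si](C)(C)C
F3 | step 8 | 1,5-dibromo-2-(2,4-dibromophenoxy)-4-methoxy-3-(methoxymethoxy)benzene | COCOc1c(OC)c(Br)cc(Br)c1Oc1ccc(Br)cc1Br
F4 | step 8 | 3,5-dibromo-2-(2,4-dibromophenoxy)-6-methoxyphenol | COc1c(O)c(Oc2ccc(Br)cc2Br)c(Br)cc1Br
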